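The readings are simulated with constants of no real substance; scatter was added.

- The constants I could read from maple and oak were apparent first-order constants for the left-handed substrate, in what is a kinetic resolution: oak's left-handed product levelled at 50.1 %.

in all of them: left-handed substrate 0.050 M; right-handed substrate 0.050 M

| run | reagent | free catalyst | remark |
|---|---|---|---|
| maple | 2 equiv | 0.5 mol% | run made earlier |
| oak | 2 equiv | 2 mol% | run made earlier |
| flask | 2.00 equiv | 1 mol% |  |

| run | time / h | left-handed product / % | left-handed substrate / % |
|---|---|---|---|
| maple | 2.50 | 12.5 | 37.2 |
| maple | 6.00 | 26.3 | 23.2 |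
| maple | 12.0 | 38.8 | 10.6 |
| maple | 20.0 | 46.4 | 3.4 |
| oak | 2.50 | 37.4 | 13.3 |
| oak | 6.00 | 48.6 | 1.1 |
| oak | 12.0 | 50.1 | 0 |
| oak | 20.0 | 50.1 | 0 |

(readings scatter by 0.3 percentage points)

* factor on the rate of making left-handed product when 50 % of the left-handed substrate and right-handed substrate together are converted if reagent is charged twice over
* factor on the rate when 50 % of the left-handed substrate and right-handed substrate together are converted if free catalyst is charged at 5 mol% instead

- free catalyst is single-handed; left-handed substrate and right-handed substrate are mirror images of each other, charged as a racemate, each of them at the stated concentration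
- no earlier run changes the charge of reagent; that part of a forecast is a guess

- From the start to the first reading, maple gave 0.118 h⁻¹ and oak 0.530 h⁻¹, so the early way gave an order in catalyst of 1.08, and going from 1 mol% to 5 mol% gave a factor of 5.70.
- The second way used the last readable stretch of each run: 12.0 h to 20.0 h in maple gave 0.142 h⁻¹, and 2.50 h to 6.00 h in oak gave 0.712 h⁻¹.
- Those gave 1.16, the late loading order: the logarithm of the ratio of the late constants over the logarithm of the ratio of the loadings.
- The late way gave a factor of 6.49, higher than the early way, so the two parted.
- The early way cheated here, since it compared unlike stretches: by 2.50 h oak's left-handed substrate stood at 13.3 %, lower than maple's 37.2 %, whereas maple's last reading, with left-handed product at 46.4 % and so close to 50 % conversion, held 3.4 % of left-handed substrate. The late way had its own weakness, oak's reading of 1.1 % against a scatter of 0.3 percentage points.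
- I committed to 6.49, assuming similar [left-handed substrate] at that point in both charges. No earlier run changed the reagent, so I reckoned no factor for it.
- The forecast gave 5.5 for the catalyst and 1.6 for the reagent, and called the response to catalyst “slightly more than linear”; its catalyst factor stood below mine.
- The flask gave 6.52 for the catalyst and 2.56 for the reagent, both above the forecast.

    free catalyst + left-handed substrate ⇌ catalyst intermediate A (K = 370 L mol⁻¹, k = 2.10 L mol⁻¹ s⁻¹)
    free catalyst + right-handed substrate ⇌ catalyst intermediate B (K = 74.0 L mol⁻¹, k = 0.700 L mol⁻¹ s⁻¹)
    reagent + catalyst intermediate A → free catalyst + left-handed product (k = 0.110 L mol⁻¹ s⁻¹)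
    reagent + catalyst intermediate B → free catalyst + right-handed product (k = 0.0130 L mol⁻¹ s⁻¹)
    free catalyst → spent catalyst (k = 3.30 × 10⁻⁵ s⁻¹)

- At 15.0 h in the flask, the forward use of free catalyst by left-handed substrate was 0.042 of its forward use by right-handed substrate, less than parity, with 51.7 % of the catalyst as catalyst intermediate B against 2.16 % as catalyst intermediate A. Maple's late constant, carried to 1 mol% by the late loading order, gives 0.318 h⁻¹, and the flask's left-handed substrate fell from 6.21 % to 0.573 % between 7.50 h and 15.0 h, at 0.318 h⁻¹.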